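**Retrosynthetic overview**
- Target 20 ⇐ desilylation ⇐ Evans–Tishchenko reduction of the trans-fused hydroxy ene-dione 17 with silyloxybenzaldehyde 18, which makes the tertiary ester and the C4 carbinol together.
- 17 ⇐ allylic oxidation and ring-fusion epimerisation ⇐ hydroazulenol 15 ⇐ 6,10-closure of the C10 ketyl onto C6 of cycloheptadienone 13 (five-membered ring, formed last).
- 13 ⇐ epoxide-to-ketone 1,2-hydride shift ⇐ dienone 11 ⇐ ring expansion of cyclopropyl enone 10, in which C1 moves from C6 to C7 through the bridged cyclopropane (seven-membered ring, formed second).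
- 10 ⇐ enol acetate 6 ⇐ gold-carbenoid 1,6-closure of dehydronerolidyl acetate 5 (six-membered bisabolane-type ring plus the C1–C7 bond, formed first) ⇐ (E)-geranylacetone 1 and an acetylide.
- Farnesane numbering (C1–C11) is used in the reasoning; names use bicycloheptane or azulene locants.

Assumption: the (R)-ligand gold catalyst of step 2 gives the (1S,6R,7S) antipode of 6 (the (S)-ligand is used if the sense of induction is the opposite), and commercial (E)-geranylacetone of at least 96 % E-purity is used.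

**Step 1**
Reactants: 1 (E)-geranylacetone, (5E)-6,10-dimethylundeca-5,9-dien-2-one; 2 ethynylmagnesium bromide; 3 acetic anhydride
Product: 5 (6E)-3,7,11-trimethyldodeca-6,10-dien-1-yn-3-yl acetate (racemic at C3), via bromomagnesium alkoxide 4 (not isolated)
Conditions: HC≡CMgBr, THF, 0 °C to rt; then Ac2O, DMAP (cat.), rt
Reagents that add atoms: ethynylmagnesium bromide (2), C#C[Mg]Br; acetic anhydride (3), CC(=O)OC(C)=O
Why: Grignard 1,2-addition of the acetylide to the methyl ketone followed by O-acylation of the magnesium alkoxide in the same flask; the carbinol centre forms as a racemate and is erased in step 2.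

**Step 2**
Reactants: 5 (6E)-3,7,11-trimethyldodeca-6,10-dien-1-yn-3-yl acetate
Product: 6 (1S,6R,7S)-3,7-dimethyl-7-(4-methylpent-3-en-1-yl)bicyclo[4.1.0]hept-2-en-2-yl acetate
Conditions: (R)-DTBM-SEGPHOS(AuCl)2 (2.5 mol %), AgSbF6 (5 mol %), MeNO2, −25 °C
Reagents that add atoms: none
Why: Proposed new method: cationic monovalent gold triggers a 1,2-acyloxy shift (Rautenstrauch/Ohloff type) to a vinyl gold carbenoid in which the propargylic centre is no longer stereogenic, and this carbenoid cyclopropanates the E-6,7-alkene inside the chiral bisphosphine pocket, stereospecifically placing the 7-methyl cis and the side chain trans to the six-membered ring and setting C1, C6 and C7 in one event; the closest known chemistry is the racemic gold- or platinum-catalysed cycloisomerisation of this same acetate to the sesquicarene enol acetate, and enantioselective gold-carbenoid cyclopropanation with propargyl esters using this ligand class.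

**Step 3**
Reactants: 6 (1S,6R,7S)-3,7-dimethyl-7-(4-methylpent-3-en-1-yl)bicyclo[4.1.0]hept-2-en-2-yl acetate
Product: 10 (1S,6R,7S)-3,7-dimethyl-7-(4-methylpent-3-en-1-yl)bicyclo[4.1.0]hept-3-en-2-one, via lithium enolate 7 (not isolated), via selenide 8 (not isolated), via selenoxide 9 (not isolated)
Conditions: MeLi (2.1 equiv), THF, 0 °C; PhSeBr, −78 °C; then 30 % H2O2, pyridine, CH2Cl2, 0 °C to rt
Reagents that add atoms: none
Why: Cleavage of the enol acetate with MeLi gives the regiodefined lithium enolate, and α-selenation followed by selenoxide syn-elimination (Reich–Sharpless dehydrogenation) introduces the 3,4-double bond without touching the cyclopropane stereocentres.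

**Step 4**
Reactants: 10 (1S,6R,7S)-3,7-dimethyl-7-(4-methylpent-3-en-1-yl)bicyclo[4.1.0]hept-3-en-2-one
Product: 11 (6R)-2,6-dimethyl-6-(4-methylpent-3-en-1-yl)cyclohepta-2,4-dien-1-one
Conditions: KOt-Bu (0.3 equiv), t-BuOH, 60 °C
Reagents that add atoms: none
Why: Carenone-to-eucarvone-type ring expansion, in which γ-deprotonation gives a dienolate that opens the C1–C6 cyclopropane bond, so C1 is transferred from C6 to C7 as in the bisabolyl-to-daucyl 1,2-shift; only the quaternary centre survives and it stays configured because no bond to it is broken.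

**Step 5**
Reactants: 11 (6R)-2,6-dimethyl-6-(4-methylpent-3-en-1-yl)cyclohepta-2,4-dien-1-one
Product: 13 (6R)-2,6-dimethyl-6-(4-methyl-3-oxopentyl)cyclohepta-2,4-dien-1-one, via epoxide 12 (not isolated)
Conditions: mCPBA (1.05 equiv), NaHCO3, CH2Cl2, 0 °C; wash; then BF3·OEt2 (0.3 equiv), CH2Cl2, −78 °C
Reagents that add atoms: mCPBA, OOC(=O)c1cccc(Cl)c1
Why: Prilezhaev epoxidation selects the isolated trisubstituted alkene over the electron-poor dienone, and the Meinwald rearrangement (opening at the tertiary carbon, then 1,2-hydride shift, the counterpart of the biosynthetic C10-to-C11 hydride shift) gives the isopropyl ketone; both epoxide epimers converge.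

**Step 6**
Reactants: 13 (6R)-2,6-dimethyl-6-(4-methyl-3-oxopentyl)cyclohepta-2,4-dien-1-one
Product: 15 (3R,3aS,8aR)-3-hydroxy-6,8a-dimethyl-3-(propan-2-yl)-2,3,3a,4,8,8a-hexahydroazulen-7(1H)-one (cis-fused), via deconjugated enone 14 (not isolated)
Conditions: SmI2 (2.5 equiv), HMPA, t-BuOH (2.2 equiv), THF, −78 to 0 °C; aq. NH4Cl; then DBU (0.2 equiv), CH2Cl2, rt
Reagents that add atoms: none
Why: SmI2 ketyl–olefin reductive cyclisation in the 5-exo mode, the nucleophilic C10 ketyl adding to the electrophilic dienone δ-carbon C6 (the polarity of the biosynthetic 6,10-closure); the three-atom tether reaches C6 only on its own face, which gives the cis ring fusion, and the samarium-bound oxygen takes the usual position anti to the dienolate arm, which places the hydroxyl syn to the angular methyl (3R), before DBU brings the double bond back into conjugation.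

**Step 7**
Reactants: 15 (3R,3aS,8aR)-3-hydroxy-6,8a-dimethyl-3-(propan-2-yl)-2,3,3a,4,8,8a-hexahydroazulen-7(1H)-one
Product: 17 (3R,3aR,8aR)-3-hydroxy-6,8a-dimethyl-3-(propan-2-yl)-2,3,3a,8a-tetrahydroazulene-4,7(1H,8H)-dione (trans-fused), via cis-fused ene-dione 16 (not isolated)
Conditions: Rh2(cap)4 (dirhodium tetrakis(caprolactamate), 1 mol %), t-BuOOH (70 % aq., 5 equiv), K2CO3, CH2Cl2, rt; then DBU (0.2 equiv), rt
Reagents that add atoms: tert-butyl hydroperoxide, CC(C)(C)OO
Why: Dirhodium-catalysed allylic C–H oxidation turns the γ-methylene of the enone into the ene-dione, and the now enolisable ring-fusion CH (C3a) epimerises under base to the trans-fused isomer, which is favoured because the C4 carbonyl carbon moves trans to the isopropyl group on the neighbouring carbon and cis to the hydroxyl (hydrogen bond).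

**Step 8**
Reactants: 17 (3R,3aR,8aR)-3-hydroxy-6,8a-dimethyl-3-(propan-2-yl)-2,3,3a,8a-tetrahydroazulene-4,7(1H,8H)-dione; 18 4-[(tert-butyldimethylsilyl)oxy]benzaldehyde
Product: 19 (3R,3aS,4S,8aR)-4-hydroxy-6,8a-dimethyl-7-oxo-3-(propan-2-yl)-1,2,3,3a,4,7,8,8a-octahydroazulen-3-yl 4-[(tert-butyldimethylsilyl)oxy]benzoate
Conditions: 18 (6 equiv), SmI2 (0.3 equiv, premixed with 18), THF, −10 °C
Reagents that add atoms: 4-[(tert-butyldimethylsilyl)oxy]benzaldehyde (18), CC(C)(C)[Si](C)(C)Oc1ccc(C=O)cc1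
Why: Evans–Tishchenko reduction, in which the hemiacetal formed between the tertiary hydroxyl and the aldehyde transfers hydride within a chelate of trivalent samarium to the β-ketone from the face of that oxygen, giving the 1,3-anti relationship (4S) and leaving the acyl group on the tertiary oxygen; the C7 ketone has no β-hydroxyl and is not reduced.

**Step 9**
Reactants: 19 (3R,3aS,4S,8aR)-4-hydroxy-6,8a-dimethyl-7-oxo-3-(propan-2-yl)-1,2,3,3a,4,7,8,8a-octahydroazulen-3-yl 4-[(tert-butyldimethylsilyl)oxy]benzoate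
Product: 20 (3R,3aS,4S,8aR)-4-hydroxy-6,8a-dimethyl-7-oxo-3-(propan-2-yl)-1,2,3,3a,4,7,8,8a-octahydroazulen-3-yl 4-hydroxybenzoate
Conditions: HF·pyridine, pyridine, THF, 0 °C
Reagents that add atoms: none
Why: Fluoride cleavage of the aryl silyl ether under buffered, weakly acidic conditions, which leaves the hindered tertiary benzoate in place and avoids base-induced acyl migration to the free secondary hydroxyl.

**Compound list**
1 | (E)-geranylacetone, (5E)-6,10-dimethylundeca-5,9-dien-2-one | CC(=O)CC/C=C(\C)CCC=C(C)C | starting material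
2 | ethynylmagnesium bromide | C#C[Mg]Br | starting material
3 | acetic anhydride | CC(=O)OC(C)=O | starting material
4 | bromomagnesium (6E)-3,7,11-trimethyldodeca-6,10-dien-1-yn-3-olate (racemic) | C#CC(C)(O[Mg]Br)CC/C=C(\C)CCC=C(C)C | intermediate (not isolated)
5 | (6E)-3,7,11-trimethyldodeca-6,10-dien-1-yn-3-yl acetate (racemic at C3) | C#CC(C)(OC(C)=O)CC/C=C(\C)CCC=C(C)C | intermediate
6 | (1S,6R,7S)-3,7-dimethyl-7-(4-methylpent-3-en-1-yl)bicyclo[4.1.0]hept-2-en-2-yl acetate | CC(=O)OC1=C(C)CC[C@@H]2[C@H]1[C@@]2(C)CCC=C(C)C | intermediate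
7 | lithium (1S,6R,7S)-3,7-dimethyl-7-(4-methylpent-3-en-1-yl)bicyclo[4.1.0]hept-2-en-2-olate | [Li]OC1=C(C)CC[C@@H]2[C@H]1[C@@]2(C)CCC=C(C)C | intermediate (not isolated)
8 | (1S,6R,7S)-3,7-dimethyl-7-(4-methylpent-3-en-1-yl)-3-(phenylselanyl)bicyclo[4.1.0]heptan-2-one (C3 epimers) | CC1([Se]c3ccccc3)CC[C@@H]2[C@H](C1=O)[C@@]2(C)CCC=C(C)C | intermediate (not isolated)
9 | (1S,6R,7S)-3,7-dimethyl-7-(4-methylpent-3-en-1-yl)-3-(phenylseleninyl)bicyclo[4.1.0]heptan-2-one (epimers at C3 and Se) | CC1([Se](=O)c3ccccc3)CC[C@@H]2[C@H](C1=O)[C@@]2(C)CCC=C(C)C | intermediate (not isolated)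
10 | (1S,6R,7S)-3,7-dimethyl-7-(4-methylpent-3-en-1-yl)bicyclo[4.1.0]hept-3-en-2-one | CC1=CC[C@@H]2[C@H](C1=O)[C@@]2(C)CCC=C(C)C | intermediate
11 | (6R)-2,6-dimethyl-6-(4-methylpent-3-en-1-yl)cyclohepta-2,4-dien-1-one | CC1=CC=C[C@](C)(CCC=C(C)C)CC1=O | intermediate
12 | (6R)-6-[2-(3,3-dimethyloxiran-2-yl)ethyl]-2,6-dimethylcyclohepta-2,4-dien-1-one (both oxirane epimers) | CC1=CC=C[C@](C)(CCC2OC2(C)C)CC1=O | intermediate (not isolated)
13 | (6R)-2,6-dimethyl-6-(4-methyl-3-oxopentyl)cyclohepta-2,4-dien-1-one | CC1=CC=C[C@](C)(CCC(=O)C(C)C)CC1=O | intermediate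
14 | (3R,3aS,8aR)-3-hydroxy-6,8a-dimethyl-3-(propan-2-yl)-2,3,3a,6,8,8a-hexahydroazulen-7(1H)-one (C6 epimers) | CC1C=C[C@H]2[C@](C)(CC[C@@]2(O)C(C)C)CC1=O | intermediate (not isolated)
15 | (3R,3aS,8aR)-3-hydroxy-6,8a-dimethyl-3-(propan-2-yl)-2,3,3a,4,8,8a-hexahydroazulen-7(1H)-one (cis-fused) | CC1=CC[C@H]2[C@](C)(CC[C@@]2(O)C(C)C)CC1=O | intermediate
16 | (3R,3aS,8aR)-3-hydroxy-6,8a-dimethyl-3-(propan-2-yl)-2,3,3a,8a-tetrahydroazulene-4,7(1H,8H)-dione (cis-fused) | CC1=CC(=O)[C@H]2[C@](C)(CC[C@@]2(O)C(C)C)CC1=O | intermediate (not isolated)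
17 | (3R,3aR,8aR)-3-hydroxy-6,8a-dimethyl-3-(propan-2-yl)-2,3,3a,8a-tetrahydroazulene-4,7(1H,8H)-dione (trans-fused) | CC1=CC(=O)[C@@H]2[C@](C)(CC[C@@]2(O)C(C)C)CC1=O | intermediate
18 | 4-[(tert-butyldimethylsilyl)oxy]benzaldehyde | CC(C)(C)[Si](C)(C)Oc1ccc(C=O)cc1 | starting material
19 | (3R,3aS,4S,8aR)-4-hydroxy-6,8a-dimethyl-7-oxo-3-(propan-2-yl)-1,2,3,3a,4,7,8,8a-octahydroazulen-3-yl 4-[(tert-butyldimethylsilyl)oxy]benzoate | CC1=C[C@H](O)[C@@H]2[C@](C)(CC[C@@]2(OC(=O)c2ccc(O[Si](C)(C)C(C)(C)C)cc2)C(C)C)CC1=O | intermediate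
20 | (3R,3aS,4S,8aR)-4-hydroxy-6,8a-dimethyl-7-oxo-3-(propan-2-yl)-1,2,3,3a,4,7,8,8a-octahydroazulen-3-yl 4-hydroxybenzoate | CC1=C[C@H](O)[C@@H]2[C@](C)(CC[C@@]2(OC(=O)c2ccc(O)cc2)C(C)C)CC1=O | target

**Step count and risks**
Total steps: 9. Longest linear sequence: 9 (from 1).

Steps most likely to fail:

1. Step 2 (enantioselectivity of the gold cyclisation; the racemic reaction is known, the ligand-controlled version is not). The fallback sets out from 4 and comes back at 10, and replaces catalyst control by a covalent auxiliary. Alkoxide 4 is acylated with (R)-MTPA chloride instead of acetic anhydride to give (6E)-3,7,11-trimethyldodeca-6,10-dien-1-yn-3-yl (2S)-3,3,3-trifluoro-2-methoxy-2-phenylpropanoate F1. Achiral AuCl3 cyclises it to two diastereomeric enol esters, from which (1S,6R,7S)-3,7-dimethyl-7-(4-methylpent-3-en-1-yl)bicyclo[4.1.0]hept-2-en-2-yl (2S)-3,3,3-trifluoro-2-methoxy-2-phenylpropanoate F2 is separated by chromatography or crystallisation. K2CO3 in MeOH releases (1S,6R,7S)-3,7-dimethyl-7-(4-methylpent-3-en-1-yl)bicyclo[4.1.0]heptan-2-one F3, and 2-iodoxybenzoic acid in DMSO dehydrogenates it to 10.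

2. Step 6 (competing simple reduction or pinacol coupling of the dienone, and the sense of the two new stereocentres). The fallback sets out from 13 and comes back at 17, and closes the five-membered ring as an aldol instead of a ketyl addition. DMDO epoxidises the 4,5-alkene of the ring to (6R)-4,5-epoxy-2,6-dimethyl-6-(4-methyl-3-oxopentyl)cyclohept-2-en-1-one F4. DBU opens this γ,δ-epoxy enone from its γ-carbanion to the enolate of (6S)-2,6-dimethyl-6-(4-methyl-3-oxopentyl)cyclohept-2-ene-1,4-dione F5, and this enolate adds to the isopropyl ketone in an intramolecular aldol. The aldol is reversible and the ring-fusion centre is enolisable, so the mixture is left to settle towards 17, in which the isopropyl group is trans to the ring carbonyl carbon.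

3. Step 8 (hemiacetal formation at the hindered tertiary hydroxyl, and retro-aldol of 17 on the Lewis acid). The fallback sets out from 17 and comes back at 20, and separates reduction from acylation. Me4NBH(OAc)3 in MeCN/AcOH gives, by hydroxyl-directed anti reduction, (3R,3aS,4S,8aR)-3,4-dihydroxy-6,8a-dimethyl-3-(propan-2-yl)-2,3,3a,4,8,8a-hexahydroazulen-7(1H)-one F6. TESOTf and 2,6-lutidine silylate only the secondary hydroxyl to give (3R,3aS,4S,8aR)-3-hydroxy-6,8a-dimethyl-3-(propan-2-yl)-4-[(triethylsilyl)oxy]-2,3,3a,4,8,8a-hexahydroazulen-7(1H)-one F7. KN(SiMe3)2 followed by 4-[(tert-butyldimethylsilyl)oxy]benzoyl chloride acylates the tertiary alkoxide to give (3R,3aS,4S,8aR)-6,8a-dimethyl-7-oxo-3-(propan-2-yl)-4-[(triethylsilyl)oxy]-1,2,3,3a,4,7,8,8a-octahydroazulen-3-yl 4-[(tert-butyldimethylsilyl)oxy]benzoate F8. HF·pyridine then removes both silyl groups to give 20.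

**Further compounds**
F1 | step 2 | (6E)-3,7,11-trimethyldodeca-6,10-dien-1-yn-3-yl (2S)-3,3,3-trifluoro-2-methoxy-2-phenylpropanoate (both C3 epimers) | C#CC(C)(OC(=O)[C@@](OC)(c1ccccc1)C(F)(F)F)CC/C=C(\C)CCC=C(C)C
F2 | step 2 | (1S,6R,7S)-3,7-dimethyl-7-(4-methylpent-3-en-1-yl)bicyclo[4.1.0]hept-2-en-2-yl (2S)-3,3,3-trifluoro-2-methoxy-2-phenylpropanoate | O=C(OC1=C(C)CC[C@@H]2[C@H]1[C@@]2(C)CCC=C(C)C)[C@@](OC)(c1ccccc1)C(F)(F)F
F3 | step 2 | (1S,6R,7S)-3,7-dimethyl-7-(4-methylpent-3-en-1-yl)bicyclo[4.1.0]heptan-2-one (C3 epimers) | CC1CC[C@@H]2[C@H](C1=O)[C@@]2(C)CCC=C(C)C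
F4 | step 6 | (6R)-4,5-epoxy-2,6-dimethyl-6-(4-methyl-3-oxopentyl)cyclohept-2-en-1-one (either epoxide face) | CC1=CC2OC2[C@](C)(CCC(=O)C(C)C)CC1=O
F5 | step 6 | (6S)-2,6-dimethyl-6-(4-methyl-3-oxopentyl)cyclohept-2-ene-1,4-dione | CC1=CC(=O)C[C@](C)(CCC(=O)C(C)C)CC1=O
F6 | step 8 | (3R,3aS,4S,8aR)-3,4-dihydroxy-6,8a-dimethyl-3-(propan-2-yl)-2,3,3a,4,8,8a-hexahydroazulen-7(1H)-one | CC1=C[C@H](O)[C@@H]2[C@](C)(CC[C@@]2(O)C(C)C)CC1=O
F7 | step 8 | (3R,3aS,4S,8aR)-3-hydroxy-6,8a-dimethyl-3-(propan-2-yl)-4-[(triethylsilyl)oxy]-2,3,3a,4,8,8a-hexahydroazulen-7(1H)-one | CC1=C[C@H](O[Si](CC)(CC)CC)[C@@H]2[C@](C)(CC[C@@]2(O)C(C)C)CC1=O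
F8 | step 8 | (3R,3aS,4S,8aR)-6,8a-dimethyl-7-oxo-3-(propan-2-yl)-4-[(triethylsilyl)oxy]-1,2,3,3a,4,7,8,8a-octahydroazulen-3-yl 4-[(tert-butyldimethylsilyl)oxy]benzoate | CC1=C[C@H](O[Si](CC)(CC)CC)[C@@H]2[C@](C)(CC[C@@]2(OC(=O)c2ccc(O[Si](C)(C)C(C)(C)C)cc2)C(C)C)CC1=O
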